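## Retrosynthetic overview

1. Target 35 comes from oxidation of a 2‑alkyl‑4‑chloro‑5‑methylresorcinol (34) to the hydroxy‑p‑quinone. The ring ketone is unmasked late from a C1 pivalate, and the (S)‑carbinol comes from CBS reduction of (E)‑enone 29.
2. Enone 29 comes from an intermolecular boron aldol of ethyl ketone 16 (cyclohexane fragment) with arylacetaldehyde 25 (aromatic fragment), then dehydration. This C(Me)–CH bond joins the two halves.
3. Ketone 16 comes from (S)‑3‑allyl‑4‑methylcyclohex‑2‑enone 7: conjugate methylation anti to the C4 methyl sets C3, enolate methylation sets C2, and the allyl group becomes the 2‑oxobutyl arm. Enone 7 comes from (S)‑4‑methylcyclohexenone 5, made by an organocatalytic Michael addition of propanal to methyl vinyl ketone and aldol condensation.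
4. Aldehyde 25 comes from orcinol: bis‑MOM ether, ortho‑lithiation/allylation, chlorination, MOM to TBS exchange, alkene cleavage.
5. Ring order: the cyclohexane ring is closed in step 2; the benzene ring is bought (orcinol); the quinone ring is generated from it in the last step.

Assumption: the configuration is read from the SMILES as ring (2R,3S,4S) (C2‑Me cis to C3‑Me, trans to C4‑Me and to the side chain), carbinol S, alkene E. The stereochemical outcomes of steps 1, 6 and 20 are predictions from standard models, not experimental results. Ar = 2,6‑bis[(tert‑butyldimethylsilyl)oxy]‑3‑chloro‑4‑methylphenyl.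

## Route

Step 1
Reactants: 1 propanal; 2 but‑3‑en‑2‑one
Product: 3 (S)‑2‑methyl‑5‑oxohexanal
Conditions: (R)‑2‑[methoxy(diphenyl)methyl]pyrrolidine (5 mol %), ethyl 3,4‑dihydroxybenzoate (20 mol %), neat, 4 °C
Reagents that add atoms: none
Why: Enamine‑catalysed intermolecular Michael addition in which the diphenylmethoxymethyl arm blocks one face of the (E)‑enamine, so the enone adds to the other face and sets the future C4 methyl centre as S.

Step 2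
Reactants: 3 (S)‑2‑methyl‑5‑oxohexanal
Product: 5 (S)‑4‑methylcyclohex‑2‑en‑1‑one, via ketol 4 (not isolated)
Conditions: LiOH·H2O (10 mol %), i‑PrOH, rt
Reagents that add atoms: none
Why: Intramolecular aldol condensation (methyl ketone enolate onto the aldehyde, then E1cB loss of water) closes the six‑membered ring quickly under catalytic base, which limits erosion of the stereocentre.

Step 3
Reactants: 5 (S)‑4‑methylcyclohex‑2‑en‑1‑one
Product: 6 trimethyl{[(3R,4S)‑4‑methyl‑3‑(prop‑2‑en‑1‑yl)cyclohex‑1‑en‑1‑yl]oxy}silane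
Conditions: allylMgBr (2 equiv), CuBr·SMe2 (1 equiv), Me3SiCl (2.5 equiv), THF, −78 °C; Et3N
Reagents that add atoms: allylmagnesium bromide, C=CC[Mg]Br; chlorotrimethylsilane, C[Si](C)(C)Cl
Why: Silyl‑accelerated conjugate addition of an allylcopper reagent occurs anti to the C4 methyl and the enolate is trapped regiospecifically as the silyl enol ether; the new C3 centre is erased in step 4.

Step 4
Reactants: 6 trimethyl{[(3R,4S)‑4‑methyl‑3‑(prop‑2‑en‑1‑yl)cyclohex‑1‑en‑1‑yl]oxy}silane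
Product: 7 (S)‑4‑methyl‑3‑(prop‑2‑en‑1‑yl)cyclohex‑2‑en‑1‑one
Conditions: Pd(OAc)2 (1.05 equiv), MeCN, rt
Reagents that add atoms: none
Why: Saegusa–Ito oxidation, in which the palladium enolate at C2 loses the C3 hydrogen by β‑hydride elimination, re‑forms the enone with the allyl group at C3 and leaves C4 untouched.

Step 5
Reactants: 7 (S)‑4‑methyl‑3‑(prop‑2‑en‑1‑yl)cyclohex‑2‑en‑1‑one
Product: 8 trimethyl{[(3S,4S)‑3,4‑dimethyl‑3‑(prop‑2‑en‑1‑yl)cyclohex‑1‑en‑1‑yl]oxy}silane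
Conditions: Me2CuLi (from MeLi and CuI, 2 equiv), Me3SiCl (3 equiv), Et2O–THF, −78 to −20 °C; Et3N
Reagents that add atoms: methyllithium, [Li]C (used as lithium dimethylcuprate, [Li+].C[Cu-]C); chlorotrimethylsilane, C[Si](C)(C)Cl
Why: Silyl‑accelerated cuprate conjugate addition delivers the methyl group to C3 anti to the C4 methyl, creating the quaternary centre (3S) with the allyl arm cis to the C4 methyl.

Step 6
Reactants: 8 trimethyl{[(3S,4S)‑3,4‑dimethyl‑3‑(prop‑2‑en‑1‑yl)cyclohex‑1‑en‑1‑yl]oxy}silane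
Product: 10 (2R,3S,4S)‑2,3,4‑trimethyl‑3‑(prop‑2‑en‑1‑yl)cyclohexan‑1‑one, via lithium enolate 9 (not isolated)
Conditions: MeLi (1.05 equiv), THF, 0 °C; then MeI (5 equiv), DMPU, −78 to −30 °C
Reagents that add atoms: iodomethane, CI
Why: Regiospecific enolate generation from the silyl enol ether followed by kinetic SN2 methylation, where axial attack anti to the pseudoaxial allyl group and away from the C4 methyl places the new methyl cis to the C3 methyl (2R).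

Step 7
Reactants: 10 (2R,3S,4S)‑2,3,4‑trimethyl‑3‑(prop‑2‑en‑1‑yl)cyclohexan‑1‑one
Product: 11 (1S,2R,3S,4S)‑2,3,4‑trimethyl‑3‑(prop‑2‑en‑1‑yl)cyclohexan‑1‑ol
Conditions: LiBH(s‑Bu)3, THF, −78 °C; then NaOH, H2O2
Reagents that add atoms: none
Why: Bulky‑hydride reduction by equatorial attack masks the ketone at once, so the kinetically set and probably less stable C2 centre cannot epimerise in later basic steps; the C1 configuration is inconsequential because C1 is re‑oxidised in step 23.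

Step 8
Reactants: 11 (1S,2R,3S,4S)‑2,3,4‑trimethyl‑3‑(prop‑2‑en‑1‑yl)cyclohexan‑1‑ol
Product: 12 (1S,2R,3S,4S)‑2,3,4‑trimethyl‑3‑(prop‑2‑en‑1‑yl)cyclohexyl 2,2‑dimethylpropanoate
Conditions: t‑BuCOCl, pyridine, DMAP (cat.), CH2Cl2, 40 °C
Reagents that add atoms: pivaloyl chloride, CC(C)(C)C(=O)Cl
Why: Acylation gives a pivalate that survives Grignard, boron aldol, borane and silylation chemistry and is later removed by hydride, orthogonal to the silyl ethers.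

Step 9
Reactants: 12 (1S,2R,3S,4S)‑2,3,4‑trimethyl‑3‑(prop‑2‑en‑1‑yl)cyclohexyl 2,2‑dimethylpropanoate
Product: 14 (1S,2R,3S,4S)‑2,3,4‑trimethyl‑3‑(2‑oxoethyl)cyclohexyl 2,2‑dimethylpropanoate, via diol 13 (not isolated)
Conditions: OsO4 (2 mol %), NaIO4 (4 equiv), 2,6‑lutidine, dioxane–H2O, rt
Reagents that add atoms: osmium tetroxide, O=[Os](=O)(=O)=O (catalytic oxygen carrier); sodium periodate, [Na+].[O-]I(=O)(=O)=O
Why: Lemieux–Johnson oxidative cleavage (dihydroxylation then periodate glycol cleavage) converts the terminal alkene into the neopentyl‑type aldehyde without touching the ester.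

Step 10
Reactants: 14 (1S,2R,3S,4S)‑2,3,4‑trimethyl‑3‑(2‑oxoethyl)cyclohexyl 2,2‑dimethylpropanoate
Product: 15 (1S,2R,3S,4S)‑3‑(2‑hydroxybutyl)‑2,3,4‑trimethylcyclohexyl 2,2‑dimethylpropanoate (both carbinol epimers)
Conditions: EtMgBr (1.2 equiv), THF, −78 °C; H2O
Reagents that add atoms: ethylmagnesium bromide, CC[Mg]Br
Why: Grignard 1,2‑addition to the aldehyde is far faster than attack on the hindered pivalate at −78 °C; the new carbinol centre is removed in step 11.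

Step 11
Reactants: 15 (1S,2R,3S,4S)‑3‑(2‑hydroxybutyl)‑2,3,4‑trimethylcyclohexyl 2,2‑dimethylpropanoate
Product: 16 (1S,2R,3S,4S)‑2,3,4‑trimethyl‑3‑(2‑oxobutyl)cyclohexyl 2,2‑dimethylpropanoate
Conditions: Dess–Martin periodinane, CH2Cl2, rt
Reagents that add atoms: none
Why: Dess–Martin oxidation of the secondary alcohol gives the ethyl ketone that serves as the aldol donor.

Step 12
Reactants: 17 orcinol (5‑methylbenzene‑1,3‑diol)
Product: 18 1,3‑bis(methoxymethoxy)‑5‑methylbenzene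
Conditions: MeOCH2Cl (2.5 equiv), i‑Pr2NEt, CH2Cl2, 0 °C to rt
Reagents that add atoms: chloromethyl methyl ether, COCCl
Why: Williamson‑type O‑alkylation installs two acetal ethers that direct the ortho‑lithiation in step 13.

Step 13
Reactants: 18 1,3‑bis(methoxymethoxy)‑5‑methylbenzene
Product: 20 1,3‑bis(methoxymethoxy)‑5‑methyl‑2‑(prop‑2‑en‑1‑yl)benzene, via aryllithium 19 (not isolated)
Conditions: n‑BuLi, THF, 0 °C; then allyl bromide, −78 °C to rt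
Reagents that add atoms: allyl bromide, C=CCBr
Why: Directed ortho‑metalation occurs only at the position flanked by both MOM ethers, and the aryllithium is alkylated by allyl bromide.

Step 14
Reactants: 20 1,3‑bis(methoxymethoxy)‑5‑methyl‑2‑(prop‑2‑en‑1‑yl)benzene
Product: 21 4‑chloro‑1,3‑bis(methoxymethoxy)‑5‑methyl‑2‑(prop‑2‑en‑1‑yl)benzene
Conditions: N‑chlorosuccinimide (1.0 equiv), MeCN, rt, dark
Reagents that add atoms: N‑chlorosuccinimide, O=C1CCC(=O)N1Cl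
Why: Electrophilic aromatic chlorination of the very electron‑rich ring, whose two free positions are equivalent by symmetry, gives a single monochloride faster than the terminal alkene reacts.

Step 15
Reactants: 21 4‑chloro‑1,3‑bis(methoxymethoxy)‑5‑methyl‑2‑(prop‑2‑en‑1‑yl)benzene
Product: 22 4‑chloro‑5‑methyl‑2‑(prop‑2‑en‑1‑yl)benzene‑1,3‑diol
Conditions: conc. HCl (cat.), MeOH, 50 °C
Reagents that add atoms: none
Why: Acid‑catalysed acetal exchange with methanol removes both MOM groups at this robust early stage, so that the final phenol deprotection can be done with fluoride and not acid.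

Step 16
Reactants: 22 4‑chloro‑5‑methyl‑2‑(prop‑2‑en‑1‑yl)benzene‑1,3‑diol
Product: 23 1,3‑bis[(tert‑butyldimethylsilyl)oxy]‑4‑chloro‑5‑methyl‑2‑(prop‑2‑en‑1‑yl)benzene
Conditions: t‑BuMe2SiCl (2.5 equiv), imidazole, DMF, rt
Reagents that add atoms: tert‑butyldimethylsilyl chloride, CC(C)(C)[Si](C)(C)Cl
Why: Imidazole‑mediated O‑silylation gives aryl silyl ethers that tolerate the boron aldol, mesylation, borane, hydride and periodinane steps and are cleaved by buffered fluoride.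

Step 17
Reactants: 23 1,3‑bis[(tert‑butyldimethylsilyl)oxy]‑4‑chloro‑5‑methyl‑2‑(prop‑2‑en‑1‑yl)benzene
Product: 25 2‑Ar‑acetaldehyde, via diol 24 (not isolated)
Conditions: OsO4 (2 mol %), NaIO4 (4 equiv), 2,6‑lutidine, dioxane–H2O, rt; used at once
Reagents that add atoms: osmium tetroxide, O=[Os](=O)(=O)=O (catalytic oxygen carrier); sodium periodate, [Na+].[O-]I(=O)(=O)=O
Why: Lemieux–Johnson cleavage of the allyl group gives the arylacetaldehyde under near‑neutral conditions that spare the electron‑rich arene and the silyl ethers.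

Step 18
Reactants: 16 (1S,2R,3S,4S)‑2,3,4‑trimethyl‑3‑(2‑oxobutyl)cyclohexyl 2,2‑dimethylpropanoate; 25 2‑Ar‑acetaldehyde
Product: 27 (1S,2R,3S,4S)‑3‑(5‑Ar‑4‑hydroxy‑3‑methyl‑2‑oxopentyl)‑2,3,4‑trimethylcyclohexyl 2,2‑dimethylpropanoate (syn aldol; two diastereomers), via boron enolate 26 (not isolated)
Conditions: n‑Bu2BOTf (1.2 equiv), i‑Pr2NEt (1.5 equiv), CH2Cl2, −78 to 0 °C; then 25, −78 °C; KH2PO4/K2HPO4 buffer (pH 7), MeOH, H2O2, 0 °C
Reagents that add atoms: none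
Why: Intermolecular boron aldol addition, with soft enolisation on the ethyl side only (the other α‑CH2 is neopentyl) and a closed six‑membered transition state, joins the two fragments without enolising the acidic arylacetaldehyde; both new centres are removed in step 19.

Step 19
Reactants: 27 (1S,2R,3S,4S)‑3‑(5‑Ar‑4‑hydroxy‑3‑methyl‑2‑oxopentyl)‑2,3,4‑trimethylcyclohexyl 2,2‑dimethylpropanoate
Product: 29 (1S,2R,3S,4S)‑3‑[(3E)‑5‑Ar‑3‑methyl‑2‑oxopent‑3‑en‑1‑yl]‑2,3,4‑trimethylcyclohexyl 2,2‑dimethylpropanoate, via mesylate 28 (not isolated)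
Conditions: MeSO2Cl (1.5 equiv), Et3N (5 equiv), CH2Cl2, 0 °C to rt
Reagents that add atoms: none
Why: Mesylation and E1cB elimination through the ketone enolate complete the aldol condensation and give the thermodynamically preferred (E)‑α‑methyl enone; only a mild amine base is used so the double bond does not drift toward the arene.

Step 20
Reactants: 29 (1S,2R,3S,4S)‑3‑[(3E)‑5‑Ar‑3‑methyl‑2‑oxopent‑3‑en‑1‑yl]‑2,3,4‑trimethylcyclohexyl 2,2‑dimethylpropanoate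
Product: 30 (1S,2R,3S,4S)‑3‑[(2S,3E)‑5‑Ar‑2‑hydroxy‑3‑methylpent‑3‑en‑1‑yl]‑2,3,4‑trimethylcyclohexyl 2,2‑dimethylpropanoate
Conditions: (R)‑1‑methyl‑3,3‑diphenyltetrahydro‑1H,3H‑pyrrolo[1,2‑c][1,3,2]oxazaborole (0.5 equiv), catecholborane (2 equiv), toluene, −78 °C; MeOH
Reagents that add atoms: none
Why: Corey–Bakshi–Shibata reduction in which the α‑branched alkenyl group acts as the large substituent and the CH2 arm as the small one, so the (R)‑catalyst delivers hydride to give the (S)‑allylic alcohol under reagent control.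

Step 21
Reactants: 30 (1S,2R,3S,4S)‑3‑[(2S,3E)‑5‑Ar‑2‑hydroxy‑3‑methylpent‑3‑en‑1‑yl]‑2,3,4‑trimethylcyclohexyl 2,2‑dimethylpropanoate
Product: 31 (1S,2R,3S,4S)‑3‑[(2S,3E)‑5‑Ar‑3‑methyl‑2‑(triethylsilyloxy)pent‑3‑en‑1‑yl]‑2,3,4‑trimethylcyclohexyl 2,2‑dimethylpropanoate
Conditions: Et3SiOTf, 2,6‑lutidine, CH2Cl2, −78 °C
Reagents that add atoms: triethylsilyl trifluoromethanesulfonate, CC[Si](CC)(CC)OS(=O)(=O)C(F)(F)F
Why: O‑Silylation protects the allylic alcohol so that only the ring carbinol is oxidised in step 23.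

Step 22
Reactants: 31 (1S,2R,3S,4S)‑3‑[(2S,3E)‑5‑Ar‑3‑methyl‑2‑(triethylsilyloxy)pent‑3‑en‑1‑yl]‑2,3,4‑trimethylcyclohexyl 2,2‑dimethylpropanoate
Product: 32 (1S,2R,3S,4S)‑3‑[(2S,3E)‑5‑Ar‑3‑methyl‑2‑(triethylsilyloxy)pent‑3‑en‑1‑yl]‑2,3,4‑trimethylcyclohexan‑1‑ol
Conditions: i‑Bu2AlH (3 equiv), CH2Cl2, −78 to −40 °C; aq. potassium sodium tartrate
Reagents that add atoms: none
Why: Reductive ester cleavage frees the ring alcohol with a non‑basic, fluoride‑free reagent that leaves the three silyl ethers, the alkene and the aryl chloride intact.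

Step 23
Reactants: 32 (1S,2R,3S,4S)‑3‑[(2S,3E)‑5‑Ar‑3‑methyl‑2‑(triethylsilyloxy)pent‑3‑en‑1‑yl]‑2,3,4‑trimethylcyclohexan‑1‑ol
Product: 33 (2R,3S,4S)‑3‑[(2S,3E)‑5‑Ar‑3‑methyl‑2‑(triethylsilyloxy)pent‑3‑en‑1‑yl]‑2,3,4‑trimethylcyclohexan‑1‑one
Conditions: Dess–Martin periodinane, pyridine, CH2Cl2, 0 °C to rt
Reagents that add atoms: none
Why: Buffered Dess–Martin oxidation regenerates the ring ketone under non‑enolising conditions, so the C2 centre set in step 6 is kept.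

Step 24
Reactants: 33 (2R,3S,4S)‑3‑[(2S,3E)‑5‑Ar‑3‑methyl‑2‑(triethylsilyloxy)pent‑3‑en‑1‑yl]‑2,3,4‑trimethylcyclohexan‑1‑one
Product: 34 (2R,3S,4S)‑3‑[(2S,3E)‑5‑(3‑chloro‑2,6‑dihydroxy‑4‑methylphenyl)‑2‑hydroxy‑3‑methylpent‑3‑en‑1‑yl]‑2,3,4‑trimethylcyclohexan‑1‑one
Conditions: Bu4NF, AcOH (1:1, 4 equiv), THF, 0 °C to rt
Reagents that add atoms: none
Why: Fluoride‑mediated desilylation buffered with acetic acid removes the two aryl silyl ethers and the triethylsilyl ether without the base or acid that would epimerise C2 or ionise the allylic alcohol.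

Step 25
Reactants: 34 (2R,3S,4S)‑3‑[(2S,3E)‑5‑(3‑chloro‑2,6‑dihydroxy‑4‑methylphenyl)‑2‑hydroxy‑3‑methylpent‑3‑en‑1‑yl]‑2,3,4‑trimethylcyclohexan‑1‑one
Product: 35 2‑chloro‑5‑hydroxy‑6‑{(2E,4S)‑4‑hydroxy‑3‑methyl‑5‑[(1S,2R,6S)‑1,2,6‑trimethyl‑3‑oxocyclohexyl]pent‑2‑en‑1‑yl}‑3‑methylcyclohexa‑2,5‑diene‑1,4‑dione (target)
Conditions: (KSO3)2NO (2.5 equiv), KH2PO4 buffer, acetone–H2O, 0 °C to rt
Reagents that add atoms: potassium nitrosodisulfonate, [K+].[K+].[O]N(S(=O)(=O)[O-])S(=O)(=O)[O-]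
Why: Teuber oxidation, in which the phenoxyl radical is trapped by a second nitrosodisulfonate at the only free ring position (para to the hydroxyl flanked by the side chain and chlorine), collapses to the hydroxy‑p‑quinone at near‑neutral pH that does not disturb the ketone α‑centre or the allylic alcohol.

## Compound list

1 | propanal | CCC=O | starting material
2 | but‑3‑en‑2‑one (methyl vinyl ketone) | CC(=O)C=C | starting material
3 | (S)‑2‑methyl‑5‑oxohexanal | C[C@H](C=O)CCC(C)=O | intermediate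
4 | (4S)‑3‑hydroxy‑4‑methylcyclohexan‑1‑one (ketol, C3 epimers) | O=C1CC(O)[C@@H](C)CC1 | intermediate (not isolated)
5 | (S)‑4‑methylcyclohex‑2‑en‑1‑one | O=C1C=C[C@@H](C)CC1 | intermediate
6 | trimethyl{[(3R,4S)‑4‑methyl‑3‑(prop‑2‑en‑1‑yl)cyclohex‑1‑en‑1‑yl]oxy}silane | C[Si](C)(C)OC1=C[C@H](CC=C)[C@@H](C)CC1 | intermediate
7 | (S)‑4‑methyl‑3‑(prop‑2‑en‑1‑yl)cyclohex‑2‑en‑1‑one | O=C1C=C(CC=C)[C@@H](C)CC1 | intermediate
8 | trimethyl{[(3S,4S)‑3,4‑dimethyl‑3‑(prop‑2‑en‑1‑yl)cyclohex‑1‑en‑1‑yl]oxy}silane | C[Si](C)(C)OC1=C[C@@](C)(CC=C)[C@@H](C)CC1 | intermediate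
9 | lithium (3S,4S)‑3,4‑dimethyl‑3‑(prop‑2‑en‑1‑yl)cyclohex‑1‑en‑1‑olate | [Li+].[O-]C1=C[C@@](C)(CC=C)[C@@H](C)CC1 | intermediate (not isolated)
10 | (2R,3S,4S)‑2,3,4‑trimethyl‑3‑(prop‑2‑en‑1‑yl)cyclohexan‑1‑one | O=C1[C@H](C)[C@@](C)(CC=C)[C@@H](C)CC1 | intermediate
11 | (1S,2R,3S,4S)‑2,3,4‑trimethyl‑3‑(prop‑2‑en‑1‑yl)cyclohexan‑1‑ol | O[C@@H]1[C@H](C)[C@@](C)(CC=C)[C@@H](C)CC1 | intermediate
12 | (1S,2R,3S,4S)‑2,3,4‑trimethyl‑3‑(prop‑2‑en‑1‑yl)cyclohexyl 2,2‑dimethylpropanoate | CC(C)(C)C(=O)O[C@@H]1[C@H](C)[C@@](C)(CC=C)[C@@H](C)CC1 | intermediate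
13 | (1S,2R,3S,4S)‑3‑(2,3‑dihydroxypropyl)‑2,3,4‑trimethylcyclohexyl 2,2‑dimethylpropanoate (carbinol epimers) | CC(C)(C)C(=O)O[C@@H]1[C@H](C)[C@@](C)(CC(O)CO)[C@@H](C)CC1 | intermediate (not isolated)
14 | (1S,2R,3S,4S)‑2,3,4‑trimethyl‑3‑(2‑oxoethyl)cyclohexyl 2,2‑dimethylpropanoate | CC(C)(C)C(=O)O[C@@H]1[C@H](C)[C@@](C)(CC=O)[C@@H](C)CC1 | intermediate
15 | (1S,2R,3S,4S)‑3‑(2‑hydroxybutyl)‑2,3,4‑trimethylcyclohexyl 2,2‑dimethylpropanoate (carbinol epimers) | CC(C)(C)C(=O)O[C@@H]1[C@H](C)[C@@](C)(CC(O)CC)[C@@H](C)CC1 | intermediate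
16 | (1S,2R,3S,4S)‑2,3,4‑trimethyl‑3‑(2‑oxobutyl)cyclohexyl 2,2‑dimethylpropanoate | CC(C)(C)C(=O)O[C@@H]1[C@H](C)[C@@](C)(CC(=O)CC)[C@@H](C)CC1 | intermediate
17 | orcinol (5‑methylbenzene‑1,3‑diol) | Cc1cc(O)cc(O)c1 | starting material
18 | 1,3‑bis(methoxymethoxy)‑5‑methylbenzene | Cc1cc(OCOC)cc(OCOC)c1 | intermediate
19 | [2,6‑bis(methoxymethoxy)‑4‑methylphenyl]lithium | [Li]c1c(OCOC)cc(C)cc1OCOC | intermediate (not isolated)
20 | 1,3‑bis(methoxymethoxy)‑5‑methyl‑2‑(prop‑2‑en‑1‑yl)benzene | C=CCc1c(OCOC)cc(C)cc1OCOC | intermediate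
21 | 4‑chloro‑1,3‑bis(methoxymethoxy)‑5‑methyl‑2‑(prop‑2‑en‑1‑yl)benzene | C=CCc1c(OCOC)cc(C)c(Cl)c1OCOC | intermediate
22 | 4‑chloro‑5‑methyl‑2‑(prop‑2‑en‑1‑yl)benzene‑1,3‑diol | C=CCc1c(O)cc(C)c(Cl)c1O | intermediate
23 | 1,3‑bis[(tert‑butyldimethylsilyl)oxy]‑4‑chloro‑5‑methyl‑2‑(prop‑2‑en‑1‑yl)benzene | C=CCc1c(O[Si](C)(C)C(C)(C)C)cc(C)c(Cl)c1O[Si](C)(C)C(C)(C)C | intermediate
24 | 3‑Ar‑propane‑1,2‑diol | OCC(O)Cc1c(O[Si](C)(C)C(C)(C)C)cc(C)c(Cl)c1O[Si](C)(C)C(C)(C)C | intermediate (not isolated)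
25 | 2‑{2,6‑bis[(tert‑butyldimethylsilyl)oxy]‑3‑chloro‑4‑methylphenyl}acetaldehyde | O=CCc1c(O[Si](C)(C)C(C)(C)C)cc(C)c(Cl)c1O[Si](C)(C)C(C)(C)C | intermediate
26 | dibutylboron (Z)‑enolate of 16 | CC(C)(C)C(=O)O[C@@H]1[C@H](C)[C@@](C)(C/C(OB(CCCC)CCCC)=C/C)[C@@H](C)CC1 | intermediate (not isolated)
27 | (1S,2R,3S,4S)‑3‑(5‑Ar‑4‑hydroxy‑3‑methyl‑2‑oxopentyl)‑2,3,4‑trimethylcyclohexyl 2,2‑dimethylpropanoate (syn, two diastereomers) | CC(C)(C)C(=O)O[C@@H]1[C@H](C)[C@@](C)(CC(=O)C(C)C(O)Cc2c(O[Si](C)(C)C(C)(C)C)cc(C)c(Cl)c2O[Si](C)(C)C(C)(C)C)[C@@H](C)CC1 | intermediate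
28 | (1S,2R,3S,4S)‑3‑[5‑Ar‑4‑(methanesulfonyloxy)‑3‑methyl‑2‑oxopentyl]‑2,3,4‑trimethylcyclohexyl 2,2‑dimethylpropanoate | CC(C)(C)C(=O)O[C@@H]1[C@H](C)[C@@](C)(CC(=O)C(C)C(OS(C)(=O)=O)Cc2c(O[Si](C)(C)C(C)(C)C)cc(C)c(Cl)c2O[Si](C)(C)C(C)(C)C)[C@@H](C)CC1 | intermediate (not isolated)
29 | (1S,2R,3S,4S)‑3‑[(3E)‑5‑Ar‑3‑methyl‑2‑oxopent‑3‑en‑1‑yl]‑2,3,4‑trimethylcyclohexyl 2,2‑dimethylpropanoate | CC(C)(C)C(=O)O[C@@H]1[C@H](C)[C@@](C)(CC(=O)/C(C)=C/Cc2c(O[Si](C)(C)C(C)(C)C)cc(C)c(Cl)c2O[Si](C)(C)C(C)(C)C)[C@@H](C)CC1 | intermediate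
30 | (1S,2R,3S,4S)‑3‑[(2S,3E)‑5‑Ar‑2‑hydroxy‑3‑methylpent‑3‑en‑1‑yl]‑2,3,4‑trimethylcyclohexyl 2,2‑dimethylpropanoate | CC(C)(C)C(=O)O[C@@H]1[C@H](C)[C@@](C)(C[C@H](O)/C(C)=C/Cc2c(O[Si](C)(C)C(C)(C)C)cc(C)c(Cl)c2O[Si](C)(C)C(C)(C)C)[C@@H](C)CC1 | intermediate
31 | (1S,2R,3S,4S)‑3‑[(2S,3E)‑5‑Ar‑3‑methyl‑2‑(triethylsilyloxy)pent‑3‑en‑1‑yl]‑2,3,4‑trimethylcyclohexyl 2,2‑dimethylpropanoate | CC(C)(C)C(=O)O[C@@H]1[C@H](C)[C@@](C)(C[C@H](O[Si](CC)(CC)CC)/C(C)=C/Cc2c(O[Si](C)(C)C(C)(C)C)cc(C)c(Cl)c2O[Si](C)(C)C(C)(C)C)[C@@H](C)CC1 | intermediate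
32 | (1S,2R,3S,4S)‑3‑[(2S,3E)‑5‑Ar‑3‑methyl‑2‑(triethylsilyloxy)pent‑3‑en‑1‑yl]‑2,3,4‑trimethylcyclohexan‑1‑ol | O[C@@H]1[C@H](C)[C@@](C)(C[C@H](O[Si](CC)(CC)CC)/C(C)=C/Cc2c(O[Si](C)(C)C(C)(C)C)cc(C)c(Cl)c2O[Si](C)(C)C(C)(C)C)[C@@H](C)CC1 | intermediate
33 | (2R,3S,4S)‑3‑[(2S,3E)‑5‑Ar‑3‑methyl‑2‑(triethylsilyloxy)pent‑3‑en‑1‑yl]‑2,3,4‑trimethylcyclohexan‑1‑one | O=C1[C@H](C)[C@@](C)(C[C@H](O[Si](CC)(CC)CC)/C(C)=C/Cc2c(O[Si](C)(C)C(C)(C)C)cc(C)c(Cl)c2O[Si](C)(C)C(C)(C)C)[C@@H](C)CC1 | intermediate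
34 | (2R,3S,4S)‑3‑[(2S,3E)‑5‑(3‑chloro‑2,6‑dihydroxy‑4‑methylphenyl)‑2‑hydroxy‑3‑methylpent‑3‑en‑1‑yl]‑2,3,4‑trimethylcyclohexan‑1‑one | O=C1[C@H](C)[C@@](C)(C[C@H](O)/C(C)=C/Cc2c(O)cc(C)c(Cl)c2O)[C@@H](C)CC1 | intermediate
35 | 2‑chloro‑5‑hydroxy‑6‑{(2E,4S)‑4‑hydroxy‑3‑methyl‑5‑[(1S,2R,6S)‑1,2,6‑trimethyl‑3‑oxocyclohexyl]pent‑2‑en‑1‑yl}‑3‑methylcyclohexa‑2,5‑diene‑1,4‑dione | CC1=C(Cl)C(=O)C(C/C=C(\C)[C@@H](O)C[C@@]2(C)[C@@H](C)CCC(=O)[C@@H]2C)=C(O)C1=O | target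

## Step count and risks

Total steps: 25. Longest linear sequence: 19 (steps 1–11, then 18–25); the aromatic branch is 6 steps (12–17).

Steps most likely to fail:

**Step 5 (cuprate addition to the hindered β,β‑disubstituted enone).** The fallback sets out from 7 and comes back at 9. The C3 methyl is brought in as a cyclopropane methylene instead of a cuprate ligand. Corey–Chaykovsky reaction of 7 with dimethylsulfoxonium methylide (Me3S(O)I, NaH, DMSO) cyclopropanates the enone anti to the C4 methyl and gives (1R,5S,6R)‑5‑methyl‑6‑(prop‑2‑en‑1‑yl)bicyclo[4.1.0]heptan‑2‑one F1. Lithium in liquid NH3/THF at −78 °C then cleaves the exocyclic cyclopropane bond that overlaps with the carbonyl π system. After removal of ammonia this gives lithium enolate 9 directly, which is methylated as in step 6 to reach 10.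

**Step 6 (facial selectivity of the C2 methylation).** The fallback sets out from 8 and comes back at 10. If the alkylation favours the 2‑epimer, the order of events at C2 is inverted so that a proton, not the methyl group, arrives last on the preferred face.
- Mukaiyama–Mannich reaction of 8 with dimethyl(methylidene)ammonium iodide gives (3S,4S)‑2‑[(dimethylamino)methyl]‑3,4‑dimethyl‑3‑(prop‑2‑en‑1‑yl)cyclohexan‑1‑one F2.
- MeI converts it into the trimethylammonium iodide of that Mannich base F3.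
- NaHCO3 eliminates trimethylamine to give (3S,4S)‑3,4‑dimethyl‑2‑methylidene‑3‑(prop‑2‑en‑1‑yl)cyclohexan‑1‑one F4.
- Conjugate reduction with LiBH(s‑Bu)3 at −78 °C forms lithium (3S,4S)‑2,3,4‑trimethyl‑3‑(prop‑2‑en‑1‑yl)cyclohex‑1‑en‑1‑olate F5, and kinetic protonation with 2,6‑di‑tert‑butylphenol at −78 °C gives 10.

This sequence yields the C2 epimer complementary to direct methylation, so it helps only if methylation favours the wrong epimer; it does not rescue an unselective (about 1:1) alkylation.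

**Step 20 (reagent control in the enone reduction, with a neopentyl‑type CH2 as the small group).** The fallback sets out from 29 and comes back at 30. Luche reduction (NaBH4, CeCl3·7H2O, THF–MeOH, −40 °C) gives 30 together with its carbinol epimer (1S,2R,3S,4S)‑3‑[(2R,3E)‑5‑Ar‑2‑hydroxy‑3‑methylpent‑3‑en‑1‑yl]‑2,3,4‑trimethylcyclohexyl 2,2‑dimethylpropanoate F6. The two diastereomers are separated by chromatography, and F6 is re‑oxidised with MnO2 in CH2Cl2 to 29 and recycled, so the (S)‑alcohol is collected by separation and recycling.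

## Further compounds

F1 | step 5 | (1R,5S,6R)‑5‑methyl‑6‑(prop‑2‑en‑1‑yl)bicyclo[4.1.0]heptan‑2‑one | O=C1[C@@H]2C[C@]2(CC=C)[C@@H](C)CC1
F2 | step 6 | (3S,4S)‑2‑[(dimethylamino)methyl]‑3,4‑dimethyl‑3‑(prop‑2‑en‑1‑yl)cyclohexan‑1‑one (C2 epimers) | O=C1C(CN(C)C)[C@@](C)(CC=C)[C@@H](C)CC1
F3 | step 6 | {[(2S,3S)‑2,3‑dimethyl‑6‑oxo‑2‑(prop‑2‑en‑1‑yl)cyclohexyl]methyl}trimethylammonium iodide (C1 epimers) | O=C1C(C[N+](C)(C)C)[C@@](C)(CC=C)[C@@H](C)CC1.[I-]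
F4 | step 6 | (3S,4S)‑3,4‑dimethyl‑2‑methylidene‑3‑(prop‑2‑en‑1‑yl)cyclohexan‑1‑one | O=C1C(=C)[C@@](C)(CC=C)[C@@H](C)CC1
F5 | step 6 | lithium (3S,4S)‑2,3,4‑trimethyl‑3‑(prop‑2‑en‑1‑yl)cyclohex‑1‑en‑1‑olate | [Li+].[O-]C1=C(C)[C@@](C)(CC=C)[C@@H](C)CC1
F6 | step 20 | (1S,2R,3S,4S)‑3‑[(2R,3E)‑5‑Ar‑2‑hydroxy‑3‑methylpent‑3‑en‑1‑yl]‑2,3,4‑trimethylcyclohexyl 2,2‑dimethylpropanoate | CC(C)(C)C(=O)O[C@@H]1[C@H](C)[C@@](C)(C[C@@H](O)/C(C)=C/Cc2c(O[Si](C)(C)C(C)(C)C)cc(C)c(Cl)c2O[Si](C)(C)C(C)(C)C)[C@@H](C)CC1
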